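(Readings and results come from a simulation on assumed constants; scatter was added.)

In the alder run the left-handed substrate had nearly stopped falling, from 29.0 % at 15.0 min to 27.8 % at 25.0 min, so I asked where the partner had gone.

| setting | alder | cedar | flask |
|---|---|---|---|
| left-handed substrate | 13 mM | 30 mM | 20 mM |
| right-handed substrate | 13 mM | 30 mM | 20 mM |
| partner | 40 mM | 40 mM | 40.0 mM |
| protic impurity | 0.40 mM | 0.40 mM | 0.400 mM |
| remark | run made earlier | run made earlier |  |
| time |  |  | 25 min |

| run | time / min | left-handed product / % | right-handed product / % | left-handed substrate / % |
|---|---|---|---|---|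
| alder | 2.00 | 9.8 | 5.7 | 41.4 |
| alder | 3.00 | 11.0 | 7.3 | 37.9 |
| alder | 5.00 | 14.0 | 9.4 | 34.9 |
| alder | 8.00 | 15.5 | 11.5 | 31.9 |
| alder | 10.0 | 16.1 | 12.7 | 31.0 |
| alder | 15.0 | 17.3 | 15.0 | 29.0 |
| alder | 25.0 | 18.0 | 17.8 | 27.8 |
| cedar | 4.00 | 11.6 | 7.6 | 37.9 |
| cedar | 8.00 | 13.3 | 10.1 | 34.8 |
| cedar | 10.0 | 12.7 | 10.2 | 34.9 |
| cedar | 15.0 | 14.4 | 12.0 | 33.3 |
| cedar | 20.0 | 13.7 | 13.6 | 32.8 |
| cedar | 25.0 | 14.3 | 13.2 | 33.6 |

(standard deviation of a reading: 0.5 percentage points)

- partner is single-handed; left-handed substrate and right-handed substrate are mirror images of each other, charged as a racemate, each of them at the stated concentration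
- what may be going on: partner + left-handed substrate -> left-handed product; partner + protic impurity -> quenched reagent; left-handed product <-> right-handed product; partner + right-handed substrate -> right-handed product; 2 partner -> homo dimer
- an excess is the difference of the two amounts in percent of their sum
- an excess is below zero if the other one leads
- the handed part of partner does not stay in what it makes, so the products of the two hands are mirror images too

1. excess of left-handed product over right-handed product in the product at 80 s
2. excess of left-handed product over right-handed product in the product at 25 min
3. part of the left-handed substrate and right-handed substrate charged together that has reacted at 25 min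

I kept a ledger of the partner, which I took as the limiting reagent, and followed one molecule: at each moment it meets either substrate or another partner.

1. I booked 0.40 mM of partner against the protic impurity, which left 39.6 mM usable in alder and in cedar.

2. Both products together came to 9.31 mM in alder at 25.0 min and 16.5 mM in cedar at 25.0 min.

3. I booked the rest of the partner to homo dimer, two partner to each, and counted any partner still unused with it: 30.3 mM of partner in alder and 23.1 mM in cedar.

4. I took the odds at each meeting to follow substrate over partner, so I divided the final odds, product over rest, by the substrate of both hands charged per usable partner. Alder gave 0.468 and cedar 0.471.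

5. Their mean, 0.470, is w, the fork number: final odds of product over rest, per unit of substrate charged per usable partner.

6. The new flask has 39.6 mM usable partner, so I reckoned its odds at 0.474 and its product at 12.7 mM. My reckoning was therefore 31.9 % reacted.

The forecast gave an excess of 24 % at 80 s, an excess of 2.5 % at 25 min and 31.5 % reacted at 25 min, on the ground that “most partner is lost to second-order dimerisation in competition with substrate”.

The flask gave an excess of 27.7 % at 80 s, an excess of 2.82 % at 25 min and 31.7 % reacted at 25 min.

    partner + left-handed substrate → left-handed product (k = 0.0782 /M/s)
    partner + protic impurity → quenched reagent (k = 2.87 /M/s)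
    left-handed product ⇌ right-handed product (k = 9.71 × 10⁻⁴ /s)
    partner + right-handed substrate → right-handed product (k = 0.0402 /M/s)
    2 partner → homo dimer (k = 0.147 /M/s)

The books of this flask give w = 0.467. For a neighbour flask charged with 10 mM of partner, all else held, w gives odds of 1.96, hence 15.9 % reacted. That neighbour gave 15.0 %, which is 62.4 % of its usable partner as product, against 32.1 % in the flask, and it ended with 40.3 % left-handed and 44.7 % right-handed substrate.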